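Ring A of the isoflavone is built last. It has one oxygen only, at C7, para to C4a (the carbon holding the C4 ketone); a 5-acyl-2-pyrone that undergoes cycloaddition with a ketene acetal and then decarboxylates delivers exactly this arrangement. The chromone is therefore cut at C5–C6 and C7–C8, leading back to a 3-aryl-pyrano[4,3-b]pyran-4,7-dione, in which a 2-pyrone stands in for ring A and the fully substituted, MOM-protected ring B is already attached, and to 1,1-bis(trimethylsilyloxy)ethene. One operation forms both bonds, closes ring A, releases CO2 and trimethylsilanol and leaves the C7 oxygen as a silyl ether. The pyranopyrandione comes from an arylacetone through a dienaminone and methyl malonyl chloride.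

Key step: step 8

Remarks:
- Ar = 5-methoxy-2,4-bis(methoxymethoxy)-3-(3-methylbut-2-enyl)phenyl.
- Atom numbers refer to the pyrano[4,3-b]pyran skeleton in 16 and to the chromen-4-one skeleton from 21 on; C2, C3, C4, C4a, C5, C8 and C8a keep their numbers through step 8.
- Design note: C2 and C5 are installed as aminomethylene carbons before the malonyl unit (C7, C8, C8a) is attached, so no formylating agent ever meets the nucleophilic C8 methylene.
- Assumption: the ketene acetal is prepared fresh (step 7) because it is moisture-sensitive, and racemic propylene oxide is used because the carbinol centre it creates is oxidised away.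

Step 1
Reactants: 1 4-methoxyresorcinol; 2 chloromethyl methyl ether
Product: 3 1-methoxy-2,4-bis(methoxymethoxy)benzene
Conditions: K2CO3, acetone, 0 °C → reflux
Reagents that add atoms: chloromethyl methyl ether, COCCl
Why: Williamson-type O-alkylation of both phenols by the reactive α-chloro ether installs two MOM acetals, which later act as ortho-directing groups and are removed by acid at the end.

Step 2
Reactants: 3 1-methoxy-2,4-bis(methoxymethoxy)benzene; 4 prenyl bromide
Product: 6 1-methoxy-2,4-bis(methoxymethoxy)-3-(3-methylbut-2-enyl)benzene, via aryllithium 5 (not isolated)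
Conditions: n-BuLi, THF, 0 °C; then CuI (10 mol %), 4, −78 °C → rt
Reagents that add atoms: prenyl bromide, CC(C)=CCBr
Why: Directed ortho-metalation removes the ring proton flanked by both OMOM groups, and copper-catalysed allylic substitution at the primary carbon of prenyl bromide should give the linear prenyl arene.

Step 3
Reactants: 6 1-methoxy-2,4-bis(methoxymethoxy)-3-(3-methylbut-2-enyl)benzene; 7 propylene oxide (racemic)
Product: 9 1-[Ar]propan-2-ol (racemic), via aryllithium 8 (not isolated)
Conditions: n-BuLi, THF, 0 °C; then 7, BF3·OEt2, −78 °C; aq. NaHCO3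
Reagents that add atoms: propylene oxide, CC1CO1
Why: A second directed ortho-metalation takes the only ring proton next to an OMOM group (OMOM outranks OMe as director), and BF3-assisted SN2 opening of the epoxide at its CH2 end gives the secondary alcohol, whose carbinol centre forms racemic and is erased in step 4.

Step 4
Reactants: 9 1-[Ar]propan-2-ol
Product: 10 1-[Ar]propan-2-one
Conditions: Dess–Martin periodinane, CH2Cl2, 0 °C → rt
Reagents that add atoms: none
Why: Dess–Martin oxidation converts the secondary alcohol into the ketone under near-neutral conditions that should leave the MOM acetals, the prenyl alkene and the electron-rich arene untouched.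

Step 5
Reactants: 10 1-[Ar]propan-2-one; 11 tert-butoxybis(dimethylamino)methane (Bredereck's reagent)
Product: 12 (1E,4E)-1,5-bis(dimethylamino)-2-[Ar]penta-1,4-dien-3-one
Conditions: 11 (4 equiv), toluene, 110 °C
Reagents that add atoms: tert-butoxybis(dimethylamino)methane, CC(C)(C)OC(N(C)C)N(C)C
Why: Aminomethylenation (enaminone formation) should occur at both α-carbons of the ketone, first at the more acidic benzylic CH2 and then at the methyl group, which fixes the future C2 and C5 as CH–NMe2 carbons without any regiochemical choice.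

Step 6
Reactants: 12 (1E,4E)-1,5-bis(dimethylamino)-2-[Ar]penta-1,4-dien-3-one; 13 methyl malonyl chloride
Product: 16 3-[Ar]pyrano[4,3-b]pyran-4,7-dione, via C-acylated dienaminone 14 (not isolated), via hydroxypyranone enaminone 15 (not isolated)
Conditions: 13, pyridine, CH2Cl2, −20 → 0 °C; then AcOH/H2O/THF (3:1:1), 45 °C
Reagents that add atoms: methyl malonyl chloride, COC(=O)CC(Cl)=O; water, O
Why: C-acylation of the enaminone at its only free α-CH (the future C4a), as in the acylation of β-aminoacrylates, gives 14, whose doubly acceptor-activated aminomethylene carbon is hydrolysed and lactonised onto the methyl ester (4-hydroxy-2-pyranone formation, as from alkoxymethylene-3-oxoglutarates) to give 15, after which the pyranone OH displaces the second amine in a chromone-type addition–elimination that closes the 4-pyranone ring.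

Step 7
Reactants: 17 trimethylsilyl acetate; 18 chlorotrimethylsilane
Product: 20 1,1-bis(trimethylsilyloxy)ethene, via lithium enolate 19 (not isolated)
Conditions: LiN(i-Pr)2, THF, −78 °C; then 18, −78 °C → rt; distillation
Reagents that add atoms: chlorotrimethylsilane, C[Si](C)(C)Cl
Why: Deprotonation of the silyl ester and O-silylation of its lithium enolate is the standard preparation of ketene bis(silyl) acetals.

Step 8
Reactants: 16 3-[Ar]pyrano[4,3-b]pyran-4,7-dione; 20 1,1-bis(trimethylsilyloxy)ethene
Product: 23 3-[Ar]-7-(trimethylsilyloxy)chromen-4-one, via bridged lactone adduct 21 (not isolated), via dihydrochromenone 22 (not isolated)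
Conditions: 20 (4 equiv), toluene, 110 °C, sealed tube; volatiles removed in vacuo, crude 23 used directly
Reagents that add atoms: 1,1-bis(trimethylsilyloxy)ethene, C=C(O[Si](C)(C)C)O[Si](C)(C)C
Why: Proposed new method: the 2-pyrone ring of 16 (O6–C7(=O)–C8=C8a–C4a=C5) is an electron-poor diene whose C5 is both the β-carbon of the C4 enone and the δ-carbon of the lactone, so the nucleophilic CH2 of 20 should bond there first and the silyloxy-stabilised cationic carbon should then close onto C8, a polar inverse-electron-demand Diels–Alder addition giving cage lactone 21. Retro-[4+2] extrusion of CO2 from 21 should give diene 22, and 1,2-elimination of trimethylsilanol (H from C6, one silyloxy group from C7) should aromatise it to 23, so ring A is closed by a six-membered [4+2] annulation that creates C5–C6 and C7–C8. The closest known reaction is the cycloaddition of coumalate esters and other 5-acyl-2-pyrones with ketene acetals, which gives para-alkoxybenzoates after loss of CO2 and an alcohol; it has not been shown on a 2-pyrone fused to a 4-pyranone or carrying a donor oxygen at the position corresponding to C8a. No stereocentre survives, because the two bridgeheads of 21 are fixed by the cage and are erased on aromatisation. The step needs regioselectivity (oxygen at C7, not C6), which the matched polarisation of electrophilic C5 and the nucleophilic acetal CH2 should secure, and chemoselectivity for the pyrone diene over conjugate addition at C2 of the 4-pyranone ring, which is only singly activated and shielded by the aryl group on C3.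

Step 9
Reactants: 23 3-[Ar]-7-(trimethylsilyloxy)chromen-4-one
Product: 24 Piscisoflavone A
Conditions: 3 M HCl (aq), MeOH, 40 °C
Reagents that add atoms: none
Why: Acid-catalysed acetal exchange with methanol should remove both MOM groups and solvolyse the aryl silyl ether in one operation, with the temperature kept low so that the prenyl group does not cyclise onto its neighbouring phenols.

Compound list
1 | 4-methoxyresorcinol (4-methoxybenzene-1,3-diol) | COc1ccc(O)cc1O | starting material
2 | chloromethyl methyl ether | COCCl | starting material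
3 | 1-methoxy-2,4-bis(methoxymethoxy)benzene | COCOc1ccc(OC)c(OCOC)c1 | intermediate
4 | prenyl bromide (1-bromo-3-methylbut-2-ene) | CC(C)=CCBr | starting material
5 | [3-methoxy-2,6-bis(methoxymethoxy)phenyl]lithium | [Li]c1c(OCOC)ccc(OC)c1OCOC | intermediate
6 | 1-methoxy-2,4-bis(methoxymethoxy)-3-(3-methylbut-2-enyl)benzene | COc1ccc(OCOC)c(CC=C(C)C)c1OCOC | intermediate
7 | propylene oxide (2-methyloxirane, racemic) | CC1CO1 | starting material
8 | [5-methoxy-2,4-bis(methoxymethoxy)-3-(3-methylbut-2-enyl)phenyl]lithium | [Li]c1cc(OC)c(OCOC)c(CC=C(C)C)c1OCOC | intermediate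
9 | 1-[5-methoxy-2,4-bis(methoxymethoxy)-3-(3-methylbut-2-enyl)phenyl]propan-2-ol (racemic) | CC(O)Cc1cc(OC)c(OCOC)c(CC=C(C)C)c1OCOC | intermediate
10 | 1-[5-methoxy-2,4-bis(methoxymethoxy)-3-(3-methylbut-2-enyl)phenyl]propan-2-one | CC(=O)Cc1cc(OC)c(OCOC)c(CC=C(C)C)c1OCOC | intermediate
11 | tert-butoxybis(dimethylamino)methane (Bredereck's reagent) | CC(C)(C)OC(N(C)C)N(C)C | starting material
12 | (1E,4E)-1,5-bis(dimethylamino)-2-[5-methoxy-2,4-bis(methoxymethoxy)-3-(3-methylbut-2-enyl)phenyl]penta-1,4-dien-3-one | CN(C)/C=C/C(=O)/C(=C/N(C)C)c1cc(OC)c(OCOC)c(CC=C(C)C)c1OCOC | intermediate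
13 | methyl malonyl chloride (methyl 3-chloro-3-oxopropanoate) | COC(=O)CC(Cl)=O | starting material
14 | methyl (6E)-7-(dimethylamino)-4-[(dimethylamino)methylidene]-6-[5-methoxy-2,4-bis(methoxymethoxy)-3-(3-methylbut-2-enyl)phenyl]-3,5-dioxohept-6-enoate (geometry at the diacyl aminomethylene bond labile, not defined) | COC(=O)CC(=O)C(=CN(C)C)C(=O)/C(=C/N(C)C)c1cc(OC)c(OCOC)c(CC=C(C)C)c1OCOC | intermediate
15 | 5-[(2E)-3-(dimethylamino)-2-[5-methoxy-2,4-bis(methoxymethoxy)-3-(3-methylbut-2-enyl)phenyl]prop-2-enoyl]-4-hydroxy-2H-pyran-2-one | CN(C)/C=C(c1cc(OC)c(OCOC)c(CC=C(C)C)c1OCOC)/C(=O)C2=COC(=O)C=C2O | intermediate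
16 | 3-[5-methoxy-2,4-bis(methoxymethoxy)-3-(3-methylbut-2-enyl)phenyl]pyrano[4,3-b]pyran-4,7-dione | O=C1C=C2OC=C(c3cc(OC)c(OCOC)c(CC=C(C)C)c3OCOC)C(=O)C2=CO1 | intermediate
17 | trimethylsilyl acetate | CC(=O)O[Si](C)(C)C | starting material
18 | chlorotrimethylsilane | C[Si](C)(C)Cl | starting material
19 | lithium 1-(trimethylsilyloxy)ethenolate | C=C(O[Li])O[Si](C)(C)C | intermediate
20 | 1,1-bis(trimethylsilyloxy)ethene | C=C(O[Si](C)(C)C)O[Si](C)(C)C | intermediate
21 | [4+2] adduct: 3-[5-methoxy-2,4-bis(methoxymethoxy)-3-(3-methylbut-2-enyl)phenyl]-7,7-bis(trimethylsilyloxy)-5,6,7,8-tetrahydrochromen-4-one bridged from C5 to C8 by –O–C(=O)– (oxygen on C5, carbonyl carbon on C8); racemic, bridgehead configuration fixed by the cage, one enantiomer drawn | O=C1O[C@@H]2CC(O[Si](C)(C)C)(O[Si](C)(C)C)[C@H]1C3=C2C(=O)C(c4cc(OC)c(OCOC)c(CC=C(C)C)c4OCOC)=CO3 | intermediate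
22 | 3-[5-methoxy-2,4-bis(methoxymethoxy)-3-(3-methylbut-2-enyl)phenyl]-7,7-bis(trimethylsilyloxy)-6,7-dihydrochromen-4-one | C[Si](C)(C)OC1(O[Si](C)(C)C)CC=C2C(=O)C(c3cc(OC)c(OCOC)c(CC=C(C)C)c3OCOC)=COC2=C1 | intermediate
23 | 3-[5-methoxy-2,4-bis(methoxymethoxy)-3-(3-methylbut-2-enyl)phenyl]-7-(trimethylsilyloxy)chromen-4-one | C[Si](C)(C)Oc1ccc2c(c1)occ(-c1cc(OC)c(OCOC)c(CC=C(C)C)c1OCOC)c2=O | intermediate
24 | Piscisoflavone A, 3-[2,4-dihydroxy-5-methoxy-3-(3-methylbut-2-enyl)phenyl]-7-hydroxychromen-4-one | COc1cc(-c2coc3cc(O)ccc3c2=O)c(O)c(CC=C(C)C)c1O | target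

Total step count: 9. Longest linear sequence: 8 steps (1–6, 8, 9); step 7 is a one-step side branch.

Steps most likely to fail

1. Step 8. The C8a oxygen donates into the pyrone diene, so the cycloaddition may be slower than thermal decay of the ketene acetal (oxygen-to-carbon silyl shift, hydrolysis). The acetal may also add in a conjugate sense at C2 and open the 4-pyranone ring. Fallback (known chemistry; sets out from 6, returns at 24):
   - Ortho-lithiation of 6 as in step 3 and quenching with 2-isopropoxy-4,4,5,5-tetramethyl-1,3,2-dioxaborolane should give 2-[Ar]-4,4,5,5-tetramethyl-1,3,2-dioxaborolane F1.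
   - In parallel, 2',4'-dihydroxyacetophenone is protected at its non-chelated 4-OH (MOMCl, K2CO3, acetone) to give 1-[2-hydroxy-4-(methoxymethoxy)phenyl]ethanone F2.
   - F2 is condensed with DMF dimethyl acetal to (E)-3-(dimethylamino)-1-[2-hydroxy-4-(methoxymethoxy)phenyl]prop-2-en-1-one F3, and cyclised with I2 to 3-iodo-7-(methoxymethoxy)chromen-4-one F4.
   - Suzuki–Miyaura coupling of F1 with F4 (Pd(PPh3)4 as zerovalent palladium catalyst, K2CO3, dioxane/H2O, 80 °C) should give 7-(methoxymethoxy)-3-[Ar]chromen-4-one F5.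
   - The conditions of step 9 then remove its three MOM groups to give 24.

2. Step 6. Acylation at oxygen or nitrogen, or self-condensation of 13 through its ketene, may win over C-acylation at C4a. Fallback (sets out from 6, returns at 14):
   - Lithiation of 6 as in step 3 and opening of ethylene oxide should give 2-[Ar]ethanol F6.
   - Oxidation (TEMPO, PhI(OAc)2, MeCN/H2O) gives [Ar]acetic acid F7, and 1,1'-carbonyldiimidazole converts it into 1-(imidazol-1-yl)-2-[Ar]ethanone F8.
   - F8 acylates the lithium dienolate of 2,2,6-trimethyl-4H-1,3-dioxin-4-one (LiN(SiMe3)2, THF, −78 °C) at its methyl carbon to give 2,2-dimethyl-6-[3-Ar-2-oxopropyl]-4H-1,3-dioxin-4-one F9.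
   - In F9 the future C8 is a vinylic CH of the dioxinone, so Bredereck's reagent can only aminomethylenate the two CH2 groups flanking the ketone, giving 6-[(4E)-1,5-bis(dimethylamino)-4-Ar-3-oxopenta-1,4-dien-2-yl]-2,2-dimethyl-4H-1,3-dioxin-4-one F10.
   - Heating F10 in toluene/MeOH (100 °C) expels acetone by retro-[4+2] and traps the acylketene as the methyl ester, which is 14. The aqueous acetic acid stage of step 6 then closes both rings to 16.

3. Step 5. The second condensation, at the weakly acidic methyl group of the vinylogous amide, may stall, or prolonged heating may degrade the dienaminone. Fallback (sets out from 10, returns at 12):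
   - DMF dimethyl acetal at 80 °C should condense only at the benzylic CH2 to give (3E)-4-(dimethylamino)-3-[Ar]but-3-en-2-one F11.
   - Its lithium enolate (LiN(SiMe3)2, THF, −78 °C) is formylated with ethyl formate in a Claisen condensation to give (1Z,4E)-5-(dimethylamino)-1-hydroxy-4-[Ar]penta-1,4-dien-3-one F12.
   - Dimethylammonium chloride in ethanol converts the hydroxymethylene group into the enaminone, giving 12.

Further compounds
F1 | step 8 | 2-[5-methoxy-2,4-bis(methoxymethoxy)-3-(3-methylbut-2-enyl)phenyl]-4,4,5,5-tetramethyl-1,3,2-dioxaborolane | COc1cc(B2OC(C)(C)C(C)(C)O2)c(OCOC)c(CC=C(C)C)c1OCOC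
F2 | step 8 | 1-[2-hydroxy-4-(methoxymethoxy)phenyl]ethanone | CC(=O)c1ccc(OCOC)cc1O
F3 | step 8 | (E)-3-(dimethylamino)-1-[2-hydroxy-4-(methoxymethoxy)phenyl]prop-2-en-1-one | CN(C)/C=C/C(=O)c1ccc(OCOC)cc1O
F4 | step 8 | 3-iodo-7-(methoxymethoxy)chromen-4-one | COCOc1ccc2c(c1)occ(I)c2=O
F5 | step 8 | 7-(methoxymethoxy)-3-[5-methoxy-2,4-bis(methoxymethoxy)-3-(3-methylbut-2-enyl)phenyl]chromen-4-one | COCOc1ccc2c(c1)occ(-c1cc(OC)c(OCOC)c(CC=C(C)C)c1OCOC)c2=O
F6 | step 6 | 2-[5-methoxy-2,4-bis(methoxymethoxy)-3-(3-methylbut-2-enyl)phenyl]ethanol | OCCc1cc(OC)c(OCOC)c(CC=C(C)C)c1OCOC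
F7 | step 6 | [5-methoxy-2,4-bis(methoxymethoxy)-3-(3-methylbut-2-enyl)phenyl]acetic acid | OC(=O)Cc1cc(OC)c(OCOC)c(CC=C(C)C)c1OCOC
F8 | step 6 | 1-(imidazol-1-yl)-2-[5-methoxy-2,4-bis(methoxymethoxy)-3-(3-methylbut-2-enyl)phenyl]ethanone | O=C(Cc1cc(OC)c(OCOC)c(CC=C(C)C)c1OCOC)n1ccnc1
F9 | step 6 | 2,2-dimethyl-6-{3-[5-methoxy-2,4-bis(methoxymethoxy)-3-(3-methylbut-2-enyl)phenyl]-2-oxopropyl}-4H-1,3-dioxin-4-one | CC1(C)OC(=O)C=C(CC(=O)Cc2cc(OC)c(OCOC)c(CC=C(C)C)c2OCOC)O1
F10 | step 6 | 6-{(4E)-1,5-bis(dimethylamino)-4-[5-methoxy-2,4-bis(methoxymethoxy)-3-(3-methylbut-2-enyl)phenyl]-3-oxopenta-1,4-dien-2-yl}-2,2-dimethyl-4H-1,3-dioxin-4-one | CC1(C)OC(=O)C=C(C(=CN(C)C)C(=O)/C(=C/N(C)C)c2cc(OC)c(OCOC)c(CC=C(C)C)c2OCOC)O1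
F11 | step 5 | (3E)-4-(dimethylamino)-3-[5-methoxy-2,4-bis(methoxymethoxy)-3-(3-methylbut-2-enyl)phenyl]but-3-en-2-one | CC(=O)/C(=C/N(C)C)c1cc(OC)c(OCOC)c(CC=C(C)C)c1OCOC
F12 | step 5 | (1Z,4E)-5-(dimethylamino)-1-hydroxy-4-[5-methoxy-2,4-bis(methoxymethoxy)-3-(3-methylbut-2-enyl)phenyl]penta-1,4-dien-3-one | O/C=C\C(=O)/C(=C/N(C)C)c1cc(OC)c(OCOC)c(CC=C(C)C)c1OCOC
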